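**Retrosynthetic overview**
1. Target ⇐ acidolytic removal of five 4-methoxybenzyl (PMB) groups; the arylacetic acid ⇐ oxidative cleavage of a C-allyl group (CH2CH=CH2 → CH2CO2H) on the assembled ester.
2. Ester C–O bond ⇐ Steglich coupling of (E)-2-allyl-3,4-bis(PMB-oxy)cinnamic acid with PMB-protected (R)-3-(3,4-dihydroxyphenyl)lactate.
3. Cinnamic acid ⇐ Knoevenagel–Doebner on the benzaldehyde; its 2-allyl group ⇐ aromatic Claisen rearrangement of the 3-O-allyl ether of 4-O-PMB-protocatechualdehyde.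
4. Lactate stereocentre ⇐ D-lactate dehydrogenase reduction of 3,4-dihydroxyphenylpyruvic acid ⇐ Erlenmeyer azlactone from 3,4-dihydroxybenzaldehyde and N-acetylglycine.
5. Rings: no ring of the target is built; both benzene rings come from 3,4-dihydroxybenzaldehyde. The only ring formed is the transient oxazolone (made in step 1, opened in step 2).

Assumption: PMB = 4-methoxybenzyl; the enzymes and the NAD+/NADH cofactor are catalysts and are not counted as starting materials.

**Lactate fragment (steps 1–4)**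

Step 1
Reactants: 1 3,4-dihydroxybenzaldehyde; 2 N-acetylglycine
Product: 5 (4Z)-4-(3,4-diacetoxybenzylidene)-2-methyl-1,3-oxazol-5(4H)-one, via 3,4-diacetoxybenzaldehyde 3 (not isolated), via 2-methyloxazol-5(4H)-one 4 (not isolated)
Conditions: Ac2O, NaOAc, 120 °C, 3 h; ice-water, filter
Reagents that add atoms: acetic anhydride, CC(=O)OC(C)=O
Why: Erlenmeyer–Plöchl azlactone synthesis: Ac2O acetylates both phenols and cyclodehydrates N-acetylglycine to the oxazolone, whose acidic CH2 condenses with the aldehyde to the favoured Z-azlactone (no stereocentre).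

Step 2
Reactants: 5 (4Z)-4-(3,4-diacetoxybenzylidene)-2-methyl-1,3-oxazol-5(4H)-one
Product: 7 3-(3,4-dihydroxyphenyl)-2-oxopropanoic acid, via acetamidoacrylic acid 6 (not isolated)
Conditions: 3 M HCl (aq), reflux, N2, 6 h; cool, crystallise
Reagents that add atoms: water, O
Why: Acid hydrolysis opens the azlactone and both aryl acetates, and the resulting enamide hydrolyses to the α-keto acid, which crystallises (as its enol tautomer) on cooling.

Step 3
Reactants: 7 3-(3,4-dihydroxyphenyl)-2-oxopropanoic acid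
Product: 8 (2R)-3-(3,4-dihydroxyphenyl)-2-hydroxypropanoic acid ((R)-danshensu)
Conditions: D-lactate dehydrogenase (NADH-dependent oxidoreductase), formate dehydrogenase, NAD+ (cat.), HCO2Na, KH2PO4/K2HPO4 buffer pH 7.0, degassed, 30 °C, N2; then HCl to pH 2, EtOAc
Reagents that add atoms: none
Why: Enzymatic asymmetric ketone reduction: the D-lactate dehydrogenase delivers hydride from NADH to the si face of the 2-oxo group, setting the only stereocentre as (R) in >99% ee, while formate dehydrogenase regenerates NADH and CO2 loss makes the reduction irreversible.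

Step 4
Reactants: 8 (2R)-3-(3,4-dihydroxyphenyl)-2-hydroxypropanoic acid
Product: 9 4-methoxybenzyl (2R)-3-[3,4-bis(4-methoxybenzyloxy)phenyl]-2-hydroxypropanoate
Conditions: PMBCl (3.3 equiv), K2CO3 (3.5 equiv), DMF, N2, rt → 45 °C
Reagents that add atoms: 4-methoxybenzyl chloride, COc1ccc(CCl)cc1
Why: Williamson etherification and carboxylate alkylation: K2CO3 ionises only the carboxylic acid and the two phenols, so the aliphatic 2-OH stays free and the stereocentre is not touched.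

**Cinnamic acid fragment (steps 5–9)**

Step 5
Reactants: 1 3,4-dihydroxybenzaldehyde
Product: 10 3-hydroxy-4-(4-methoxybenzyloxy)benzaldehyde
Conditions: PMBCl (1.05 equiv), NaHCO3 (1.5 equiv), NaI (0.3 equiv), DMF, 40 °C, 20 h
Reagents that add atoms: 4-methoxybenzyl chloride, COc1ccc(CCl)cc1
Why: Regioselective Williamson etherification: the weak base deprotonates only the more acidic 4-OH (para to the formyl group), so alkylation occurs there.

Step 6
Reactants: 10 3-hydroxy-4-(4-methoxybenzyloxy)benzaldehyde; 11 allyl bromide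
Product: 12 3-(allyloxy)-4-(4-methoxybenzyloxy)benzaldehyde
Conditions: K2CO3, DMF, rt, 6 h
Reagents that add atoms: none
Why: Williamson etherification of the remaining phenol with a reactive allylic halide.

Step 7
Reactants: 12 3-(allyloxy)-4-(4-methoxybenzyloxy)benzaldehyde
Product: 14 2-allyl-3-hydroxy-4-(4-methoxybenzyloxy)benzaldehyde, via ortho-dienone 13 (not isolated)
Conditions: PhNEt2, 190 °C, Ar, 4 h
Reagents that add atoms: none
Why: Aromatic Claisen ([3,3]-sigmatropic) rearrangement: C4 is blocked by the PMB ether, so the allyl group migrates to C2 and the dienone tautomerises to the phenol, while the basic solvent protects the PMB ether.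

Step 8
Reactants: 14 2-allyl-3-hydroxy-4-(4-methoxybenzyloxy)benzaldehyde
Product: 15 2-allyl-3,4-bis(4-methoxybenzyloxy)benzaldehyde
Conditions: PMBCl (1.3 equiv), K2CO3, DMF, 55 °C
Reagents that add atoms: 4-methoxybenzyl chloride, COc1ccc(CCl)cc1
Why: Williamson etherification of the hindered phenol, which is not hydrogen-bonded to the formyl group.

Step 9
Reactants: 15 2-allyl-3,4-bis(4-methoxybenzyloxy)benzaldehyde; 16 malonic acid
Product: 18 (2E)-3-[2-allyl-3,4-bis(4-methoxybenzyloxy)phenyl]prop-2-enoic acid, via benzylidenemalonic acid 17 (not isolated)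
Conditions: pyridine, piperidine (cat.), 90 °C, 4 h; then cold 1 M HCl
Reagents that add atoms: none
Why: Knoevenagel–Doebner condensation: the arylidene malonic acid decarboxylates in hot pyridine to the E-cinnamic acid only, and the base is too weak to isomerise the allyl group.

**Coupling and end game (steps 10–13)**

Step 10
Reactants: 18 (2E)-3-[2-allyl-3,4-bis(4-methoxybenzyloxy)phenyl]prop-2-enoic acid; 9 4-methoxybenzyl (2R)-3-[3,4-bis(4-methoxybenzyloxy)phenyl]-2-hydroxypropanoate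
Product: 20 4-methoxybenzyl (2R)-2-{[(2E)-3-[2-allyl-3,4-bis(4-methoxybenzyloxy)phenyl]prop-2-enoyl]oxy}-3-[3,4-bis(4-methoxybenzyloxy)phenyl]propanoate, via O-acylisourea 19 (not isolated)
Conditions: DCC (1.2 equiv), DMAP (0.15 equiv), CH2Cl2, 0 °C → rt
Reagents that add atoms: none
Why: Steglich esterification: the alcohol oxygen is acylated, so the C–O bond at the stereocentre is never broken and the (R) configuration is retained.

Step 11
Reactants: 20 4-methoxybenzyl (2R)-2-{[(2E)-3-[2-allyl-3,4-bis(4-methoxybenzyloxy)phenyl]prop-2-enoyl]oxy}-3-[3,4-bis(4-methoxybenzyloxy)phenyl]propanoate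
Product: 22 4-methoxybenzyl (2R)-2-{[(2E)-3-[3,4-bis(4-methoxybenzyloxy)-2-(2-oxoethyl)phenyl]prop-2-enoyl]oxy}-3-[3,4-bis(4-methoxybenzyloxy)phenyl]propanoate, via vicinal diol 21 (not isolated)
Conditions: OsO4 (2 mol %), NaIO4 (4 equiv), 2,6-lutidine (2 equiv), dioxane/H2O 3:1, rt; crude aldehyde used at once
Reagents that add atoms: osmium tetroxide (oxygen carrier), O=[Os](=O)(=O)=O; NaIO4 (terminal oxidant), [Na+].[O-]I(=O)(=O)=O
Why: Lemieux–Johnson oxidative cleavage: OsO4 dihydroxylates the isolated monosubstituted alkene much faster than the electron-poor, conjugated cinnamate double bond, and NaIO4 cleaves the diol to the aldehyde.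

Step 12
Reactants: 22 4-methoxybenzyl (2R)-2-{[(2E)-3-[3,4-bis(4-methoxybenzyloxy)-2-(2-oxoethyl)phenyl]prop-2-enoyl]oxy}-3-[3,4-bis(4-methoxybenzyloxy)phenyl]propanoate
Product: 23 {6-[(1E)-3-{[(2R)-1-(4-methoxybenzyloxy)-3-[3,4-bis(4-methoxybenzyloxy)phenyl]-1-oxopropan-2-yl]oxy}-3-oxoprop-1-en-1-yl]-2,3-bis(4-methoxybenzyloxy)phenyl}acetic acid
Conditions: NaClO2, NaH2PO4, 2-methyl-2-butene, t-BuOH/THF/H2O, 0 °C → rt
Reagents that add atoms: NaClO2, [Na+].[O-]Cl=O
Why: Pinnick oxidation: chlorite converts the aldehyde to the acid at pH about 4 without touching the enoate, the PMB groups or the stereocentre, and 2-methyl-2-butene scavenges the hypochlorous acid.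

Step 13
Reactants: 23 {6-[(1E)-3-{[(2R)-1-(4-methoxybenzyloxy)-3-[3,4-bis(4-methoxybenzyloxy)phenyl]-1-oxopropan-2-yl]oxy}-3-oxoprop-1-en-1-yl]-2,3-bis(4-methoxybenzyloxy)phenyl}acetic acid
Product: 24 salvianolic acid D, (2R)-2-{[(2E)-3-[2-(carboxymethyl)-3,4-dihydroxyphenyl]prop-2-enoyl]oxy}-3-(3,4-dihydroxyphenyl)propanoic acid
Conditions: TFA/CH2Cl2 1:9, C6HMe5 (20 equiv), 0 °C, 1 h; evaporate cold, C18 chromatography (MeCN/H2O, 0.1% HCO2H), lyophilise
Reagents that add atoms: none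
Why: Acidolytic cleavage of the four PMB ethers and the PMB ester: each PMB cation is trapped irreversibly by pentamethylbenzene (Friedel–Crafts), while the secondary cinnamate ester, the E-alkene and the stereocentre are inert to dilute TFA at 0 °C.

**Compound list**
1 | 3,4-dihydroxybenzaldehyde | O=Cc1ccc(O)c(O)c1 | starting material
2 | N-acetylglycine | CC(=O)NCC(=O)O | starting material
3 | 3,4-diacetoxybenzaldehyde | O=Cc1ccc(OC(C)=O)c(OC(C)=O)c1 | intermediate (not isolated)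
4 | 2-methyl-1,3-oxazol-5(4H)-one | CC1=NCC(=O)O1 | intermediate (not isolated)
5 | (4Z)-4-(3,4-diacetoxybenzylidene)-2-methyl-1,3-oxazol-5(4H)-one | CC1=N/C(=C\c2ccc(OC(C)=O)c(OC(C)=O)c2)C(=O)O1 | intermediate
6 | (2Z)-2-acetamido-3-(3,4-dihydroxyphenyl)prop-2-enoic acid | CC(=O)N/C(=C\c1ccc(O)c(O)c1)C(=O)O | intermediate (not isolated)
7 | 3-(3,4-dihydroxyphenyl)-2-oxopropanoic acid | O=C(O)C(=O)Cc1ccc(O)c(O)c1 | intermediate
8 | (2R)-3-(3,4-dihydroxyphenyl)-2-hydroxypropanoic acid | O[C@H](Cc1ccc(O)c(O)c1)C(=O)O | intermediate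
9 | 4-methoxybenzyl (2R)-3-[3,4-bis(4-methoxybenzyloxy)phenyl]-2-hydroxypropanoate | O[C@H](Cc1ccc(OCc2ccc(OC)cc2)c(OCc2ccc(OC)cc2)c1)C(=O)OCc1ccc(OC)cc1 | intermediate
10 | 3-hydroxy-4-(4-methoxybenzyloxy)benzaldehyde | O=Cc1ccc(OCc2ccc(OC)cc2)c(O)c1 | intermediate
11 | allyl bromide (3-bromoprop-1-ene) | C=CCBr | starting material
12 | 3-(allyloxy)-4-(4-methoxybenzyloxy)benzaldehyde | O=Cc1ccc(OCc2ccc(OC)cc2)c(OCC=C)c1 | intermediate
13 | 6-allyl-5-formyl-2-(4-methoxybenzyloxy)cyclohexa-2,4-dien-1-one (racemic ortho-dienone) | O=CC1=CC=C(OCc2ccc(OC)cc2)C(=O)C1CC=C | intermediate (not isolated)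
14 | 2-allyl-3-hydroxy-4-(4-methoxybenzyloxy)benzaldehyde | O=Cc1ccc(OCc2ccc(OC)cc2)c(O)c1CC=C | intermediate
15 | 2-allyl-3,4-bis(4-methoxybenzyloxy)benzaldehyde | O=Cc1ccc(OCc2ccc(OC)cc2)c(OCc2ccc(OC)cc2)c1CC=C | intermediate
16 | malonic acid | O=C(O)CC(=O)O | starting material
17 | 2-[2-allyl-3,4-bis(4-methoxybenzyloxy)benzylidene]malonic acid | O=C(O)C(=Cc1ccc(OCc2ccc(OC)cc2)c(OCc2ccc(OC)cc2)c1CC=C)C(=O)O | intermediate (not isolated)
18 | (2E)-3-[2-allyl-3,4-bis(4-methoxybenzyloxy)phenyl]prop-2-enoic acid | O=C(O)/C=C/c1ccc(OCc2ccc(OC)cc2)c(OCc2ccc(OC)cc2)c1CC=C | intermediate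
19 | O-acylisourea of 18 with N,N'-dicyclohexylcarbodiimide | C=CCc1c(/C=C/C(=O)OC(=NC2CCCCC2)NC2CCCCC2)ccc(OCc2ccc(OC)cc2)c1OCc1ccc(OC)cc1 | intermediate (not isolated)
20 | 4-methoxybenzyl (2R)-2-{[(2E)-3-[2-allyl-3,4-bis(4-methoxybenzyloxy)phenyl]prop-2-enoyl]oxy}-3-[3,4-bis(4-methoxybenzyloxy)phenyl]propanoate | C=CCc1c(/C=C/C(=O)O[C@H](Cc2ccc(OCc3ccc(OC)cc3)c(OCc3ccc(OC)cc3)c2)C(=O)OCc2ccc(OC)cc2)ccc(OCc2ccc(OC)cc2)c1OCc1ccc(OC)cc1 | intermediate
21 | 2,3-dihydroxypropyl analogue of 20 (vicinal diol, both epimers at the new carbinol carbon) | OCC(O)Cc1c(/C=C/C(=O)O[C@H](Cc2ccc(OCc3ccc(OC)cc3)c(OCc3ccc(OC)cc3)c2)C(=O)OCc2ccc(OC)cc2)ccc(OCc2ccc(OC)cc2)c1OCc1ccc(OC)cc1 | intermediate (not isolated)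
22 | 4-methoxybenzyl (2R)-2-{[(2E)-3-[3,4-bis(4-methoxybenzyloxy)-2-(2-oxoethyl)phenyl]prop-2-enoyl]oxy}-3-[3,4-bis(4-methoxybenzyloxy)phenyl]propanoate | O=CCc1c(/C=C/C(=O)O[C@H](Cc2ccc(OCc3ccc(OC)cc3)c(OCc3ccc(OC)cc3)c2)C(=O)OCc2ccc(OC)cc2)ccc(OCc2ccc(OC)cc2)c1OCc1ccc(OC)cc1 | intermediate
23 | {6-[(1E)-3-{[(2R)-1-(4-methoxybenzyloxy)-3-[3,4-bis(4-methoxybenzyloxy)phenyl]-1-oxopropan-2-yl]oxy}-3-oxoprop-1-en-1-yl]-2,3-bis(4-methoxybenzyloxy)phenyl}acetic acid | O=C(O)Cc1c(/C=C/C(=O)O[C@H](Cc2ccc(OCc3ccc(OC)cc3)c(OCc3ccc(OC)cc3)c2)C(=O)OCc2ccc(OC)cc2)ccc(OCc2ccc(OC)cc2)c1OCc1ccc(OC)cc1 | intermediate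
24 | salvianolic acid D, (2R)-2-{[(2E)-3-[2-(carboxymethyl)-3,4-dihydroxyphenyl]prop-2-enoyl]oxy}-3-(3,4-dihydroxyphenyl)propanoic acid | O=C(O)Cc1c(/C=C/C(=O)O[C@H](Cc2ccc(O)c(O)c2)C(=O)O)ccc(O)c1O | target

**Totals**
Total step count: 13 (steps 1–4 lactate fragment, steps 5–9 cinnamic acid fragment, steps 10–13 coupling and end game).
Longest linear sequence: 9 steps (1 → 10 → 12 → 14 → 15 → 18 → 20 → 22 → 23 → 24).

**Three steps most likely to fail**

Step 7 (Claisen rearrangement of 12). The PMB aryl ether must survive 190 °C next to a newly formed phenol, and some para-migration or PMB scrambling is possible. The fallback replaces the sigmatropic step by halogenation and cross-coupling; it sets out from 10 and comes back to the route at 15. Ortho-selective bromination of 10 (NBS, cat. i-Pr2NH, CH2Cl2, 0 °C; the position between OH and CHO, as for isovanillin) gives 2-bromo-3-hydroxy-4-(4-methoxybenzyloxy)benzaldehyde F1. Alkylation with PMBCl/K2CO3 in DMF gives 2-bromo-3,4-bis(4-methoxybenzyloxy)benzaldehyde F2. Stille allylation (allyltributylstannane, Pd(PPh3)4 as zerovalent palladium catalyst, toluene, 100 °C) then gives 15.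

Step 11 (chemoselective cleavage of the allyl group of 20). Osmylation of the cinnamate double bond or over-oxidation would erode the yield at a late stage. The fallback uses an electrophilic peracid, to which the enoate is inert; it sets out from 20 and comes back to the route at 22. mCPBA/NaHCO3 in CH2Cl2 (0 °C → rt) epoxidises only the terminal alkene and gives the oxiran-2-ylmethyl analogue of 20 F3 (both epimers at the oxirane carbon). H5IO6 in THF/H2O (0 °C → rt) opens the epoxide to diol 21 and cleaves it in the same flask to aldehyde 22.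

Step 13 (five-fold acidolysis of 23). The freed 2-hydroxyarylacetic acid can close to a benzofuranone in acid, PMB cations can re-alkylate the catechols, and the polar product is hard to purify. The fallback moves the acid step to a stage without the arylacetic acid, carries the phenols as acetates and makes the last step a neutral enzymatic deacetylation; it sets out from 20 and comes back to the route at 24.
- TFA/CH2Cl2 with pentamethylbenzene at 0 °C converts 20 into the 2-allyl tetraphenol acid F4.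
- Phenol-selective acetylation (Ac2O, NaHCO3, THF/H2O, 0 °C) gives the chromatographable tetraacetate F5.
- OsO4/NaIO4/2,6-lutidine in dioxane/H2O gives, through the vicinal diol F6 (not isolated), the arylacetaldehyde F7.
- NaClO2/NaH2PO4/2-methyl-2-butene gives the tetraacetyl diacid F8.
- A lipase (carboxylic ester hydrolase) in KH2PO4/K2HPO4 buffer pH 7 with 10% MeCN at 30 °C under N2 removes the four aryl acetates without touching the hindered secondary cinnamate ester and gives 24.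

**Further compounds**
F1 | step 7 | 2-bromo-3-hydroxy-4-(4-methoxybenzyloxy)benzaldehyde | O=Cc1ccc(OCc2ccc(OC)cc2)c(O)c1Br
F2 | step 7 | 2-bromo-3,4-bis(4-methoxybenzyloxy)benzaldehyde | O=Cc1ccc(OCc2ccc(OC)cc2)c(OCc2ccc(OC)cc2)c1Br
F3 | step 11 | 4-methoxybenzyl (2R)-2-{[(2E)-3-[3,4-bis(4-methoxybenzyloxy)-2-(oxiran-2-ylmethyl)phenyl]prop-2-enoyl]oxy}-3-[3,4-bis(4-methoxybenzyloxy)phenyl]propanoate (both epimers at the oxirane carbon) | C4OC4Cc1c(/C=C/C(=O)O[C@H](Cc2ccc(OCc3ccc(OC)cc3)c(OCc3ccc(OC)cc3)c2)C(=O)OCc2ccc(OC)cc2)ccc(OCc2ccc(OC)cc2)c1OCc1ccc(OC)cc1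
F4 | step 13 | (2R)-2-{[(2E)-3-(2-allyl-3,4-dihydroxyphenyl)prop-2-enoyl]oxy}-3-(3,4-dihydroxyphenyl)propanoic acid | C=CCc1c(/C=C/C(=O)O[C@H](Cc2ccc(O)c(O)c2)C(=O)O)ccc(O)c1O
F5 | step 13 | (2R)-2-{[(2E)-3-(3,4-diacetoxy-2-allylphenyl)prop-2-enoyl]oxy}-3-(3,4-diacetoxyphenyl)propanoic acid | C=CCc1c(/C=C/C(=O)O[C@H](Cc2ccc(OC(C)=O)c(OC(C)=O)c2)C(=O)O)ccc(OC(C)=O)c1OC(C)=O
F6 | step 13 | (2R)-2-{[(2E)-3-[3,4-diacetoxy-2-(2,3-dihydroxypropyl)phenyl]prop-2-enoyl]oxy}-3-(3,4-diacetoxyphenyl)propanoic acid (both epimers at the new carbinol carbon, not isolated) | OCC(O)Cc1c(/C=C/C(=O)O[C@H](Cc2ccc(OC(C)=O)c(OC(C)=O)c2)C(=O)O)ccc(OC(C)=O)c1OC(C)=O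
F7 | step 13 | (2R)-2-{[(2E)-3-[3,4-diacetoxy-2-(2-oxoethyl)phenyl]prop-2-enoyl]oxy}-3-(3,4-diacetoxyphenyl)propanoic acid | O=CCc1c(/C=C/C(=O)O[C@H](Cc2ccc(OC(C)=O)c(OC(C)=O)c2)C(=O)O)ccc(OC(C)=O)c1OC(C)=O
F8 | step 13 | (2R)-2-{[(2E)-3-[3,4-diacetoxy-2-(carboxymethyl)phenyl]prop-2-enoyl]oxy}-3-(3,4-diacetoxyphenyl)propanoic acid | O=C(O)Cc1c(/C=C/C(=O)O[C@H](Cc2ccc(OC(C)=O)c(OC(C)=O)c2)C(=O)O)ccc(OC(C)=O)c1OC(C)=O
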